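- Rings, the product of elm (the flask asked about), are what I count as left of the charge once first end groups and links are subtracted at the end of dosing, so I follow how much of the first end groups is consumed.

| flask | first end groups | second end groups | remark | time |
|---|---|---|---|---|
| elm | 0.40 M (fed, over 4.0 h) | 0.40 M | the very flask that is asked about, followed so far |  |
| maple | 0.80 M (fed, over 4.0 h) | 0.40 M | run made earlier |  |
| flask | 0.40 M (fed, over 4.0 h) | 0.400 M |  | 4.0 h |

elm run (percent of the first end groups charged)

| time / min | links / % | first end groups / % |
|---|---|---|
| 4.00 | 0.3 | 1.6 |
| 12.0 | 0.5 | 5.3 |
| 20.0 | 1.5 | 8.5 |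
| 30.0 | 0 | 8.3 |
| 40.0 | 1.8 | 14.1 |
| 60.0 | 2.0 | 16.0 |
| 80.0 | 4.3 | 18.8 |

maple run (percent of the first end groups charged)

| time / h | links / % | first end groups / % |
|---|---|---|
| 0.333 | 0 | 6.8 |
| 0.500 | 0 | 10.2 |
| 0.667 | 1.7 | 10.7 |
| 1.00 | 2.4 | 14.6 |
| 1.50 | 3.4 | 20.7 |
| 2.50 | 6.1 | 24.5 |
| 4.00 | 8.7 | 59.4 |

(standard deviation of a reading: 1 percentage point)

- links present at 4.0 h, in percent of the first end groups charged
- first end groups present at 4.0 h, in percent of the first end groups charged
- rings present at 4.0 h, in percent of the first end groups charged

- percentages count the whole charge, also what has not yet gone in

- I read maple first, taking consumption as what was fed minus what stands free. It reads 0.304 M at 2.50 h and 0.325 M at 4.00 h, although 0.300 M more is fed between the two.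
- That final reading, 0.325 M, is my stall capacity: the first end groups taken up from a charge of c(second end groups) = 0.40 M before consumption stalls, and I take second end groups as the limiting reagent in maple.
- Elm has the same c(second end groups), so at the end of dosing I expect free first end groups above 18.8% of its charge.
- In the first instants of elm, the reading at 4.00 min puts nearly all of the feed free.
- In the middle, the elm readings from 40.0 min to 80.0 min give a pseudo-first-order consumption constant of 1.09 /h. Holding that constant, I reckon feed and consumption in balance with 22.9% of the charge free.
- For the end of dosing in elm, that balance gives me 0.308 M consumed, which is less than the stall capacity, but close enough that I treat 22.9% as a low figure.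
- The maple link share of consumption, 21.4%, then gives me 16.5% links and 60.6% rings.
- The forecast, which puts first end groups higher than I do, gives 14% links, 36% first end groups and 50% rings, reading maple thus: “The second end groups have run out”.

- Elm gives 12.1% links, 28.7% first end groups and 59.3% rings, so first end groups stand above my figure.

    first end groups + second end groups → links (k = 0.900 /M/h)
    second end groups ⇌ dormant form (K = 28.0, k = 0.122 /h)
    first end groups + second end groups → rings, rate k3*[first end groups] as long as [second end groups] is above zero (k = 0.753 /h)

- At 4.00 h, elm holds 0.102 M of dormant form, with second end groups at 3.23% of their own charge. The first end groups consumed in elm come to 87.8% of the stall capacity. A neighbouring flask, the same but charged with 0.68 M of first end groups, has consumed 99.4% of it at 4.00 h, with second end groups at 0%.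

The numbers in the tables were generated by integration on assumed constants; the scatter is artificial.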